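C–C bonds cut: first C7–C9, then C9–CH3 and C7′–C9. Both halves then lead back to one isochromanone 16, which is cut at C4a′–C4′, C8a′–C1′ and C4′–CH3. (Isochromene numbering, lactone half primed, bridging methine C9.)
Enabling feature: in the lactone half the neighbouring arene carbons C4a′ and C8a′ carry C4′ and the carboxyl carbon C1′, and the C8′ oxygen sits beside C8a′. An aryne across C4a′–C8a′, polarised by that oxygen, can take up both ends of the four-atom unit C4′–C3′–O2′–C1′, which is a β-lactone, and so close the dihydropyranone ring.
Forward order: arene 1 becomes iodo triflate 9, and the lactone ring of 16 is closed in the key step. After demethylation to 17 the material is divided.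
One part of 17 receives C9 as a formyl group and then the C9 methyl (19). The other part is reduced at C1 and dehydrated to the pyran quinone methide 23. The halves are joined last at C7–C9.
Stereochemistry: C3 and C3′ come from (R)-β-butyrolactone. C4 and C4′ come from methylation anti to the C3′ methyl in the key step. C9 is set by a chiral Brønsted acid in the final coupling.

Key step: step 5

Assumption: the sense of induction of the acid catalyst in step 12 cannot be read from close analogues; the (R)-binaphthyl catalyst is written, and its mirror image takes its place should it favour the C9 epimer.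

Step 1
Reactants: 1 2-hydroxy-4,6-dimethoxybenzaldehyde
Product: 2 3,5-dimethoxy-2-methylphenol
Conditions: H2 (4 bar), Pd/C, AcOH, 40 °C
Reagents that add atoms: none
Why: Catalytic hydrogenolysis of an electron-rich aryl aldehyde to the methylarene should be clean here, because the ortho and para oxygen donors weaken the benzylic C–O bond and nothing else in 1 is reducible.

Step 2
Reactants: 2 3,5-dimethoxy-2-methylphenol
Product: 3 3,5-dimethoxy-2-methylphenyl N-isopropylcarbamate
Conditions: i-PrNCO, Et3N (cat.), CH2Cl2, rt
Reagents that add atoms: isopropyl isocyanate, CC(C)N=C=O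
Why: Base-catalysed addition of the phenol to an isocyanate should give the secondary O-aryl carbamate, which after N-silylation is a strong ortho-director and can later be removed under mild basic conditions.

Step 3
Reactants: 3 3,5-dimethoxy-2-methylphenyl N-isopropylcarbamate
Product: 7 2-iodo-3,5-dimethoxy-6-methylphenyl N-isopropylcarbamate, via N-silyl carbamate 4 (not isolated), via aryllithium 5 (not isolated), via N-silyl iodide 6 (not isolated)
Conditions: TBSOTf, TMEDA, Et2O, 0 °C to rt; n-BuLi, TMEDA, –78 °C; I2, THF, –78 °C to rt; aq. NaHSO4
Reagents that add atoms: iodine, II; tert-butyldimethylsilyl triflate, CC(C)(C)[Si](C)(C)OS(=O)(=O)C(F)(F)F (silyl group only in 4–6); n-butyllithium, [Li]CCCC (lithium only in 5)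
Why: Directed ortho-metalation: transient N-silylation masks the N–H, the carbamate and the neighbouring methoxy group then cooperate to direct n-BuLi to the one ring position between them (in preference to the site between the two methoxy groups and to the benzylic methyl), iodine traps the aryllithium, and the N–Si bond is hydrolysed on work-up.

Step 4
Reactants: 7 2-iodo-3,5-dimethoxy-6-methylphenyl N-isopropylcarbamate
Product: 9 2-iodo-3,5-dimethoxy-6-methylphenyl trifluoromethanesulfonate, via iodophenol 8 (not isolated)
Conditions: Et2NH, DBU, MeCN, 40 °C; PhNTf2, rt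
Reagents that add atoms: N-phenylbis(trifluoromethanesulfonimide), O=S(=O)(N(c1ccccc1)S(=O)(=O)C(F)(F)F)C(F)(F)F
Why: E1cB cleavage of the secondary carbamate (its carbamoyl part ends as the urea of Et2NH) followed by O-triflation of the phenoxide in the same flask is the standard close of aryne-precursor syntheses and leaves the aryl iodide untouched.

Step 5
Reactants: 9 2-iodo-3,5-dimethoxy-6-methylphenyl trifluoromethanesulfonate; 10 (R)-4-methyloxetan-2-one ((R)-β-butyrolactone)
Product: 16 (3R,4S)-6,8-dimethoxy-3,4,5-trimethylisochroman-1-one, via lactone enolate 11 (not isolated), via aryne 12 (not isolated), via aryllithium 13 (not isolated), via benzocyclobutene alkoxide 14 (not isolated), via lactone dienolate 15 (not isolated)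
Conditions: 2,2,6,6-tetramethylpiperidine, n-BuLi, THF–Et2O, 0 °C; 10, –100 °C; 9, then n-BuLi, –100 to –78 °C; MeI (excess), –78 to –20 °C; aq. NH4Cl
Reagents that add atoms: iodomethane, CI (the lithium in 11 and 13–15 comes from n-butyllithium, [Li]CCCC)
Why: Proposed new method: iodine–lithium exchange on 9 and loss of LiOTf release aryne 12 beside the preformed enolate 11, whose carbon C4′ adds at C4a′ to give aryllithium 13; this closes on the strained lactone carbonyl (4-exo-trig, C8a′–C1′) to alkoxide 14, and cleavage of the old C4′–C1′ bond shared by the two four-membered rings, directly or after reversible expulsion and return of the C3′ alkoxide, enlarges the oxetanone by two atoms to the six-membered lactone as its ortho-toluate-type dienolate 15, which MeI alkylates at C4′. The closest known reaction types are the aryne acyl-alkylation of β-keto esters, the two-carbon ring expansion of cyclic ketone enolates by arynes, the low-temperature C-alkylation of β-lactone enolates and the lateral alkylation of ortho-toluate anions, but no aryne insertion into the C(α)–C(=O) bond of a lactone is known. The driving force is the release of the strain of both small rings of 14 together with the formation of a conjugated benzylic anion. C3′ is never touched, and C4′ is set in the alkylation: MeI meets the nearly flat dienolate perpendicular to the ring and anti to the C3′ methyl, which also places the new methyl pseudoaxial and out of the plane of the C5′ methyl, so steric, stereoelectronic and peri effects all point to the trans (3R,4S) lactone, whereas protonation of a dienolate already methylated at C4′ would set these effects against each other and could be corrected only with a base strong enough to provoke ring opening. Regioselectivity at the aryne rests on the C8′ methoxy group, whose inductive pull sends the nucleophile to the distal carbon C4a′ and leaves the charge at C8a′ ortho to oxygen, and the unsubstituted enolate carbon keeps the clash with the C5′ methyl small. Chemoselectivity rests on the hindered amine being a poor aryne trap, on exchange at iodine outrunning any addition or deprotonation by n-BuLi, and on MeI being present while the mixture warms, so that 15 is alkylated before it can lose carboxylate by β-elimination.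

Step 6
Reactants: 16 (3R,4S)-6,8-dimethoxy-3,4,5-trimethylisochroman-1-one
Product: 17 (3R,4S)-6,8-dihydroxy-3,4,5-trimethylisochroman-1-one
Conditions: BBr3, CH2Cl2, –78 °C to rt; H2O
Reagents that add atoms: none
Why: Lewis-acid cleavage of aryl methyl ethers with BBr3, the C8 ether helped by chelation to the lactone carbonyl, should free both phenols without touching the lactone or the C3 and C4 stereocentres.

Step 7
Reactants: 17 (3R,4S)-6,8-dihydroxy-3,4,5-trimethylisochroman-1-one
Product: 18 (3R,4S)-6,8-dihydroxy-3,4,5-trimethyl-1-oxoisochromane-7-carbaldehyde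
Conditions: Cl2CHOMe, TiCl4, CH2Cl2, 0 °C to rt; 1 M HCl
Reagents that add atoms: dichloromethyl methyl ether, COC(Cl)Cl; water, O
Why: Rieche formylation of a titanium phenoxide should deliver the formyl group ortho to oxygen, and C7 is the only unsubstituted ring position of 17.

Step 8
Reactants: 18 (3R,4S)-6,8-dihydroxy-3,4,5-trimethyl-1-oxoisochromane-7-carbaldehyde
Product: 19 (3R,4S)-6,8-dihydroxy-7-(1-hydroxyethyl)-3,4,5-trimethylisochroman-1-one (both carbinol epimers)
Conditions: MeMgBr (3.5 equiv), THF, –78 to –20 °C; pH 7 buffer
Reagents that add atoms: methylmagnesium bromide, C[Mg]Br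
Why: Grignard addition to an aldehyde in the presence of an ester-type carbonyl: two equivalents are spent on the phenols, whose magnesium phenoxides further deactivate the hindered lactone, so the third should add only to the formyl group; the new carbinol centre is not controlled and is erased in step 12.

Step 9
Reactants: 17 (3R,4S)-6,8-dihydroxy-3,4,5-trimethylisochroman-1-one
Product: 20 (3R,4S)-6,8-bis(tert-butyldimethylsilyloxy)-3,4,5-trimethylisochroman-1-one
Conditions: TBSOTf, 2,6-lutidine, CH2Cl2, 0 °C to rt
Reagents that add atoms: tert-butyldimethylsilyl triflate, CC(C)(C)[Si](C)(C)OS(=O)(=O)C(F)(F)F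
Why: Silyl ether formation with the reactive triflate should also cap the C8 hydroxyl that is hydrogen-bonded to the lactone carbonyl, which removes the acidic protons and the phenoxide deactivation before the hydride step.

Step 10
Reactants: 20 (3R,4S)-6,8-bis(tert-butyldimethylsilyloxy)-3,4,5-trimethylisochroman-1-one
Product: 21 (3R,4S)-6,8-bis(tert-butyldimethylsilyloxy)-3,4,5-trimethylisochroman-1-ol (both anomers)
Conditions: i-Bu2AlH (1.2 equiv), toluene, –78 °C; aq. potassium sodium tartrate
Reagents that add atoms: none
Why: Partial reduction of a lactone with i-Bu2AlH at low temperature should stop at the lactol because the aluminium hemiacetal survives until work-up; the anomeric centre forms as a mixture and disappears in step 11.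

Step 11
Reactants: 21 (3R,4S)-6,8-bis(tert-butyldimethylsilyloxy)-3,4,5-trimethylisochroman-1-ol
Product: 23 (3R,4S)-6-hydroxy-3,4,5-trimethyl-3,4-dihydro-8H-isochromen-8-one (decarboxycitrinin), via lactol triol 22 (not isolated)
Conditions: Bu4NF, AcOH, THF, 0 °C; 0.1 M HCl–CH2Cl2, rt
Reagents that add atoms: none
Why: Fluoride cleavage of the aryl silyl ethers frees triol 22, whose lactol hydroxyl is ortho and para to the two phenols and should be lost as water on mild acid treatment (vinylogous dehydration of a hemiacetal), giving the conjugated quinone methide 23 with C3 and C4 unchanged.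

Step 12
Reactants: 19 (3R,4S)-6,8-dihydroxy-7-(1-hydroxyethyl)-3,4,5-trimethylisochroman-1-one; 23 decarboxycitrinin
Product: 25 dicitrinone H, via ortho-quinone methide 24 (not isolated)
Conditions: (R)-3,3′-bis(2,4,6-triisopropylphenyl)-1,1′-binaphthyl-2,2′-diyl N-triflylphosphoramide (10 mol %), 4 Å MS, CH2Cl2, –20 °C to rt
Reagents that add atoms: none
Why: Chiral Brønsted acid-catalysed conjugate addition of a cyclic 1,3-dicarbonyl-type enol to an ortho-quinone methide made in situ from an ortho-hydroxybenzylic alcohol: the strong phosphoramide (chosen because the lactone carbonyl retards ionisation) dehydrates 19 to 24, C7 of 23, the central and only free carbon of its vinylogous acid, adds to the ethylidene carbon inside the hydrogen-bonded catalyst complex, so the catalyst and not the remote ring stereocentres selects the face and sets C9 as R; since C6′ and C8′ both carry oxygen, the two ethylidene geometries of 24 offer the same local face and lead to the same configuration.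

Compound list
1 | 2-hydroxy-4,6-dimethoxybenzaldehyde | COc1cc(O)c(C=O)c(OC)c1 | starting material
2 | 3,5-dimethoxy-2-methylphenol | COc1cc(O)c(C)c(OC)c1 | intermediate
3 | 3,5-dimethoxy-2-methylphenyl N-isopropylcarbamate | COc1cc(OC(=O)NC(C)C)c(C)c(OC)c1 | intermediate
4 | 3,5-dimethoxy-2-methylphenyl N-(tert-butyldimethylsilyl)-N-isopropylcarbamate | COc1cc(OC(=O)N(C(C)C)[Si](C)(C)C(C)(C)C)c(C)c(OC)c1 | intermediate
5 | 2-lithio-3,5-dimethoxy-6-methylphenyl N-(tert-butyldimethylsilyl)-N-isopropylcarbamate | COc1c([Li])c(OC(=O)N(C(C)C)[Si](C)(C)C(C)(C)C)c(C)c(OC)c1 | intermediate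
6 | 2-iodo-3,5-dimethoxy-6-methylphenyl N-(tert-butyldimethylsilyl)-N-isopropylcarbamate | COc1c(I)c(OC(=O)N(C(C)C)[Si](C)(C)C(C)(C)C)c(C)c(OC)c1 | intermediate
7 | 2-iodo-3,5-dimethoxy-6-methylphenyl N-isopropylcarbamate | COc1c(I)c(OC(=O)NC(C)C)c(C)c(OC)c1 | intermediate
8 | 2-iodo-3,5-dimethoxy-6-methylphenol | COc1c(I)c(O)c(C)c(OC)c1 | intermediate
9 | 2-iodo-3,5-dimethoxy-6-methylphenyl trifluoromethanesulfonate | COc1cc(OC)c(C)c(OS(=O)(=O)C(F)(F)F)c1I | intermediate
10 | (R)-4-methyloxetan-2-one | C[C@@H]1CC(=O)O1 | starting material
11 | lithium enolate of (R)-4-methyloxetan-2-one | [Li]OC1=C[C@@H](C)O1 | intermediate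
12 | 3,5-dimethoxy-6-methylbenzyne (1,2-didehydro-3,5-dimethoxy-6-methylbenzene) | COC1=CC(OC)=C(C)C#C1 | intermediate
13 | (3R,4R)-3-(2-lithio-3,5-dimethoxy-6-methylphenyl)-4-methyloxetan-2-one | O=C1O[C@H](C)[C@H]1c2c(C)c(OC)cc(OC)c2[Li] | intermediate
14 | lithium alkoxide of the benzocyclobutene fused to the oxetane through C1′–C4′ (benzo-fused 2-oxabicyclo[2.2.0]hexan-1-olate) | [Li]O[C@]12O[C@H](C)[C@H]1c1c(C)c(OC)cc(OC)c12 | intermediate
15 | lithium dienolate of (R)-6,8-dimethoxy-3,5-dimethylisochroman-1-one | [Li]OC1=C2C(OC)=CC(OC)=C(C)C2=C[C@@H](C)O1 | intermediate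
16 | (3R,4S)-6,8-dimethoxy-3,4,5-trimethylisochroman-1-one | COc1cc(OC)c(C)c2c1C(=O)O[C@H](C)[C@H]2C | intermediate
17 | (3R,4S)-6,8-dihydroxy-3,4,5-trimethylisochroman-1-one | Oc1cc(O)c(C)c2c1C(=O)O[C@H](C)[C@H]2C | intermediate
18 | (3R,4S)-6,8-dihydroxy-3,4,5-trimethyl-1-oxoisochromane-7-carbaldehyde | O=Cc1c(O)c(C)c2c(c1O)C(=O)O[C@H](C)[C@H]2C | intermediate
19 | (3R,4S)-6,8-dihydroxy-7-(1-hydroxyethyl)-3,4,5-trimethylisochroman-1-one, carbinol epimers | CC(O)c1c(O)c(C)c2c(c1O)C(=O)O[C@H](C)[C@H]2C | intermediate
20 | (3R,4S)-6,8-bis(tert-butyldimethylsilyloxy)-3,4,5-trimethylisochroman-1-one | CC(C)(C)[Si](C)(C)Oc1cc(O[Si](C)(C)C(C)(C)C)c(C)c2c1C(=O)O[C@H](C)[C@H]2C | intermediate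
21 | (3R,4S)-6,8-bis(tert-butyldimethylsilyloxy)-3,4,5-trimethylisochroman-1-ol, anomers | CC(C)(C)[Si](C)(C)Oc1cc(O[Si](C)(C)C(C)(C)C)c(C)c2c1C(O)O[C@H](C)[C@H]2C | intermediate
22 | (3R,4S)-3,4,5-trimethylisochromane-1,6,8-triol, anomers | Oc1cc(O)c(C)c2c1C(O)O[C@H](C)[C@H]2C | intermediate
23 | (3R,4S)-6-hydroxy-3,4,5-trimethyl-3,4-dihydro-8H-isochromen-8-one (decarboxycitrinin) | CC1=C2C(=CO[C@H](C)[C@H]2C)C(=O)C=C1O | intermediate
24 | (3R,4S)-7-ethylidene-8-hydroxy-3,4,5-trimethyl-3,4-dihydroisochromene-1,6(7H)-dione (ortho-quinone methide) | CC=C1C(=O)C(C)=C2[C@H](C)[C@@H](C)OC(=O)C2=C1O | intermediate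
25 | dicitrinone H | CC1=C2C(=CO[C@H](C)[C@H]2C)C(=O)C([C@H](C)c2c(O)c(C)c3c(c2O)C(=O)O[C@H](C)[C@H]3C)=C1O | target

Total step count: 12.
Longest linear sequence: 10 steps (1 → 2 → 3 → 7 → 9 → 16 → 17 → 20 → 21 → 23 → 25).

Steps most likely to fail

Step 5. Several processes could defeat it:
- self-condensation of the lactone enolate before the aryne is released;
- protonation of the aryl anion, so that the sequence ends at plain α-arylation;
- stalling of the ring enlargement after the 4-exo closure;
- β-elimination of carboxylate from the dienolate before methylation.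

The fallback sets out from 9 and returns at 16 by known reactions only. Chemoselective methoxycarbonylation of the C–I bond (Pd(OAc)2, dppf, CO, MeOH, Et3N) should give methyl 2,4-dimethoxy-5-methyl-6-(trifluoromethylsulfonyloxy)benzoate F1. Suzuki–Miyaura coupling of its triflate with (Z)-but-2-en-2-ylboronic acid pinacol ester (Pd(OAc)2, SPhos, K3PO4) should give methyl 2-[(E)-but-2-en-2-yl]-4,6-dimethoxy-3-methylbenzoate F2. Asymmetric hydroboration follows, using the antipode of monoisopinocampheylborane that attacks the face leading to 3R. By analogy with 1-arylcycloalkenes this is expected to be the reagent from (–)-α-pinene. Oxidation with H2O2–NaOH then completes a syn addition of H and OH across the (E)-alkene and should give methyl 2-[(2S,3R)-3-hydroxybutan-2-yl]-4,6-dimethoxy-3-methylbenzoate F3. Warming F3 with catalytic p-TsOH in toluene closes the lactone to 16.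

Step 12. The risks are poor facial selectivity at C9, sluggish ionisation of the electron-poor benzylic alcohol, and acid-induced self-condensation of the quinone methide partner. The fallback sets out from 19 and returns at 25. It moves the generation of 24 from acidic to basic conditions and changes the catalyst class. Treatment of 19 with p-toluenesulfinic acid in CH2Cl2 should give (3R,4S)-6,8-dihydroxy-3,4,5-trimethyl-7-[1-(4-methylphenylsulfonyl)ethyl]isochroman-1-one F4. Aqueous NaHCO3 in toluene then expels sulfinate to release 24 slowly. This is done in the presence of 23 and a quinidine- or quinine-derived squaramide (the pseudoenantiomer that delivers 25), which binds the enol and the quinone methide at the same time. This is the known base-triggered asymmetric addition of 1,3-dicarbonyl compounds to ortho-quinone methides.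

Step 8. The risks are competing attack of the Grignard reagent on the lactone and loss of water from the product during isolation. The fallback sets out from 17 and returns at 19, replacing formylation and carbanion addition by acylation and hydride reduction. Friedel–Crafts C-acetylation (Ac2O, BF3·OEt2, 80 °C) at the only free position should give (3R,4S)-7-acetyl-6,8-dihydroxy-3,4,5-trimethylisochroman-1-one F5. NaBH4 in THF–EtOH at 0 °C then reduces the ketone to 19 without affecting the lactone.

Further compounds
F1 | step 5 | methyl 2,4-dimethoxy-5-methyl-6-(trifluoromethylsulfonyloxy)benzoate | COC(=O)c1c(OC)cc(OC)c(C)c1OS(=O)(=O)C(F)(F)F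
F2 | step 5 | methyl 2-[(E)-but-2-en-2-yl]-4,6-dimethoxy-3-methylbenzoate | C/C=C(\C)c1c(C)c(OC)cc(OC)c1C(=O)OC
F3 | step 5 | methyl 2-[(2S,3R)-3-hydroxybutan-2-yl]-4,6-dimethoxy-3-methylbenzoate | COC(=O)c1c(OC)cc(OC)c(C)c1[C@H](C)[C@@H](C)O
F4 | step 12 | (3R,4S)-6,8-dihydroxy-3,4,5-trimethyl-7-[1-(4-methylphenylsulfonyl)ethyl]isochroman-1-one | CC(c1c(O)c(C)c2c(c1O)C(=O)O[C@H](C)[C@H]2C)S(=O)(=O)c1ccc(C)cc1
F5 | step 8 | (3R,4S)-7-acetyl-6,8-dihydroxy-3,4,5-trimethylisochroman-1-one | CC(=O)c1c(O)c(C)c2c(c1O)C(=O)O[C@H](C)[C@H]2C
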